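**Plan**
- Ring C is cut at C3–C4 and O1–C2. Its O1–C8a–C4a–C4 unit maps onto the oxa-diene of an o-quinone methide of ring A, and its C2–C3 unit, with ring B on C3, maps onto the enol ether of an arylacetaldehyde.
- Further cuts: the C2–O bond to the auxiliary (acetal reduction) and the C3–C1' bond (alkynylzinc plus aryl bromide); C2 and C3 come from trichloroethylene.
- Forward: ring A is made as an O-Boc salicyl alcohol (steps 1–4) and ring B as its bromide (steps 5–6). The bromide is joined to the alkynyl ether of the auxiliary and semihydrogenated to the (Z)-enol ether (steps 7–9).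
- The [4+2] cycloaddition then closes ring C (step 10); acetal reduction and debenzylation finish the synthesis (steps 11–12).
- Stereochemistry: C3, the only stereocentre of the target, is set in step 10 by the (1R,2S)-2-phenylcyclohexyl group acting on a geometrically pure (Z)-enol ether. C2 is a transient centre erased in step 11.

Key step: step 10

Assumption: the (1R,2S) auxiliary is taken to direct the quinone methide to the enol-ether face that gives 3S (model in step 10); should the sense prove opposite, (1S,2R)-2-phenylcyclohexanol is used instead and nothing else changes.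

**Step 1**
Reactants: 1 2-hydroxy-3,4-dimethoxybenzaldehyde
Product: 3 2,5-dihydroxy-3,4-dimethoxybenzaldehyde, via aryl sulfate 2 (not isolated)
Conditions: K2S2O8, 10% aq NaOH, 0 °C to rt; then aq HCl, 80 °C
Reagents that add atoms: potassium peroxodisulfate, [K+].[K+].[O-]S(=O)(=O)OOS(=O)(=O)[O-]
Why: Elbs persulfate oxidation, in which the phenoxide attacks peroxodisulfate through C5, the only free position ortho or para to the phenol oxygen, and acid hydrolysis of aryl sulfate 2 should free the hydroquinone.

**Step 2**
Reactants: 3 2,5-dihydroxy-3,4-dimethoxybenzaldehyde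
Product: 4 5-(benzyloxy)-2-hydroxy-3,4-dimethoxybenzaldehyde
Conditions: NaH (2.1 equiv), DMSO, rt; BnBr (1.0 equiv); aq HCl work-up
Reagents that add atoms: benzyl bromide, BrCc1ccccc1
Why: Williamson etherification of the dianion, in which the 5-phenoxide (neither chelated to nor conjugated with the formyl group) is the more nucleophilic oxygen, so one equivalent of benzyl bromide should alkylate O5 and leave the hydrogen-bonded 2-OH free.

**Step 3**
Reactants: 4 5-(benzyloxy)-2-hydroxy-3,4-dimethoxybenzaldehyde
Product: 5 tert-butyl [4-(benzyloxy)-6-formyl-2,3-dimethoxyphenyl] carbonate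
Conditions: Boc2O, i-Pr2NEt, DMAP (cat.), THF, rt
Reagents that add atoms: di-tert-butyl dicarbonate, CC(C)(C)OC(=O)OC(=O)OC(C)(C)C
Why: DMAP-catalysed O-acylation of the only remaining phenol by Boc2O should give the aryl tert-butyl carbonate that later serves as the trigger for quinone methide release.

**Step 4**
Reactants: 5 tert-butyl [4-(benzyloxy)-6-formyl-2,3-dimethoxyphenyl] carbonate
Product: 6 tert-butyl [4-(benzyloxy)-6-(hydroxymethyl)-2,3-dimethoxyphenyl] carbonate
Conditions: BH3·THF, THF, 0 °C; then water, neutral work-up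
Reagents that add atoms: none
Why: Borane reduction of the aldehyde passes through a neutral alkoxyborane and not a metal alkoxide, so the carbonate should neither migrate nor be reduced and the quinone methide is not released prematurely.

**Step 5**
Reactants: 7 2,3-dimethoxyphenol
Product: 8 6-bromo-2,3-dimethoxyphenol
Conditions: Br2 (1.0 equiv), t-BuNH2 (2.0 equiv), toluene, −78 °C to rt
Reagents that add atoms: bromine, BrBr
Why: Amine-mediated ortho-bromination of a phenol, in which N-bromo-tert-butylamine hydrogen-bonded to the OH group delivers bromine to C6, the only free ortho carbon and also para to the 3-methoxy group, in preference to the para carbon C4.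

**Step 6**
Reactants: 8 6-bromo-2,3-dimethoxyphenol
Product: 9 2-(benzyloxy)-1-bromo-3,4-dimethoxybenzene
Conditions: BnBr, K2CO3, DMF, rt
Reagents that add atoms: benzyl bromide, BrCc1ccccc1
Why: Williamson etherification of the phenol gives a benzyl ether that should survive the organometallic, Lewis-acid and semihydrogenation steps and leave only at the final hydrogenolysis.

**Step 7**
Reactants: 10 (1R,2S)-trans-2-phenylcyclohexanol; 11 trichloroethylene
Product: 14 (E)-1,2-dichlorovinyl (1R,2S)-2-phenylcyclohexyl ether, via potassium alkoxide 12 (not isolated), via dichloroacetylene 13 (not isolated)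
Conditions: KH, THF, 0 °C to rt; then trichloroethylene, −50 °C to rt
Reagents that add atoms: none
Why: Base-induced dehydrochlorination of trichloroethylene to dichloroacetylene followed by trans addition of the alkoxide is the standard dichlorovinyl ether entry to alkynyl ethers of secondary alcohols, and the carbinol C–O bond is retained so the auxiliary keeps its configuration.

**Step 8**
Reactants: 14 (E)-1,2-dichlorovinyl (1R,2S)-2-phenylcyclohexyl ether; 9 2-(benzyloxy)-1-bromo-3,4-dimethoxybenzene
Product: 18 [2-(benzyloxy)-3,4-dimethoxyphenyl]ethynyl (1R,2S)-2-phenylcyclohexyl ether, via chloroethynyl ether 15 (not isolated), via lithium alkoxyacetylide 16 (not isolated), via alkynylzinc chloride 17 (not isolated)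
Conditions: n-BuLi (2.1 equiv), THF, −78 to −40 °C; ZnCl2, −40 to 0 °C; then 9, Pd(P(t-Bu)3)2 (cat.), rt
Reagents that add atoms: none
Why: β-Elimination to the chloroalkyne, lithium–chlorine exchange and transmetalation give an alkynylzinc chloride that should undergo Negishi coupling with the aryl bromide at room temperature, mild enough to avoid retro-ene cleavage of the sec-alkyl ynol ether.

**Step 9**
Reactants: 18 [2-(benzyloxy)-3,4-dimethoxyphenyl]ethynyl (1R,2S)-2-phenylcyclohexyl ether
Product: 19 (Z)-2-[2-(benzyloxy)-3,4-dimethoxyphenyl]vinyl (1R,2S)-2-phenylcyclohexyl ether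
Conditions: H2 (1 atm), Pd/CaCO3 poisoned with Pb(OAc)2 (Lindlar catalyst), quinoline, EtOAc, rt
Reagents that add atoms: none
Why: Lindlar semihydrogenation adds both hydrogens to one face of the alkyne, so the (Z)-enol ether should form geometrically pure, while quinoline and one equivalent of hydrogen limit over-reduction and the poisoned catalyst leaves the benzyl ether intact.

**Step 10**
Reactants: 6 tert-butyl [4-(benzyloxy)-6-(hydroxymethyl)-2,3-dimethoxyphenyl] carbonate; 19 (Z)-2-[2-(benzyloxy)-3,4-dimethoxyphenyl]vinyl (1R,2S)-2-phenylcyclohexyl ether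
Product: 23 (2S,3S)-6-(benzyloxy)-3-[2-(benzyloxy)-3,4-dimethoxyphenyl]-7,8-dimethoxy-2-{[(1R,2S)-2-phenylcyclohexyl]oxy}chroman (2,3-cis), via magnesium alkoxide 20 (not isolated), via benzylic carbonate phenoxide 21 (not isolated), via o-quinone methide 22 (not isolated)
Conditions: t-BuMgCl (1.0 equiv per 6, added slowly), 6 (1.5 equiv), 19 (1.0 equiv), toluene, −78 °C to rt; aq NH4Cl
Reagents that add atoms: none
Why: tert-Butylmagnesium chloride turns the benzylic alcohol into alkoxide 20, the Boc group shifts from the phenol oxygen to the alkoxide oxygen (21), and the magnesium phenoxide then expels tert-butyl carbonate well below room temperature, so o-quinone methide 22 is released slowly in the presence of 19. The closest known reaction type is the inverse-electron-demand hetero-Diels–Alder reaction of o-quinone methides from O-Boc salicyl alcohols with chiral alkyl vinyl ethers, which gives 2-alkoxychromans. Ring C is closed by an intermolecular, concerted but asynchronous [4+2] cycloaddition that is suprafacial on both partners: the nucleophilic aryl-bearing carbon of the enol ether bonds to the exocyclic methylene (C3–C4) ahead of closure of the carbonyl oxygen onto the alkoxy-bearing carbon (O1–C2), which fixes the 2-alkoxy-3-aryl regiochemistry. C3 is controlled by the auxiliary: with the enol ether s-trans about the O–C(vinyl) bond and the carbinol C–H eclipsing that bond, the phenyl group covers one π-face and 22 adds to the other, taken for the (1R,2S) ether to be the face that gives 3S; C2 follows from the Z geometry (2,3-cis, 2S) and is erased in step 11. Because C4 of 22 is an unsubstituted methylene, endo and exo approach give the same product, so the step needs only π-facial selectivity and a geometrically pure enol ether, the first secured by the 2-phenylcyclohexyl group and the second by step 9, while the slow release keeps self-condensation of 22 down.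

**Step 11**
Reactants: 23 (2S,3S)-6-(benzyloxy)-3-[2-(benzyloxy)-3,4-dimethoxyphenyl]-7,8-dimethoxy-2-{[(1R,2S)-2-phenylcyclohexyl]oxy}chroman
Product: 25 (3S)-6-(benzyloxy)-3-[2-(benzyloxy)-3,4-dimethoxyphenyl]-7,8-dimethoxychroman, via oxocarbenium ion 24 (not isolated)
Conditions: Et3SiH (5 equiv), BF3·OEt2 (1.5 equiv), CH2Cl2, −78 °C; aq NaHCO3
Reagents that add atoms: none
Why: Lewis-acid/silane ionic reduction of an O,O-acetal, in which BF3 ionises the exocyclic C2–O bond to ring oxocarbenium ion 24 and excess triethylsilane should reduce it at −78 °C faster than it can lose H3, so C2 becomes a methylene, C3 keeps its configuration and the auxiliary returns as the alcohol.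

**Step 12**
Reactants: 25 (3S)-6-(benzyloxy)-3-[2-(benzyloxy)-3,4-dimethoxyphenyl]-7,8-dimethoxychroman
Product: 26 (3S)-3-(2-hydroxy-3,4-dimethoxyphenyl)-7,8-dimethoxychroman-6-ol (CNP0416342.1)
Conditions: H2 (1 atm), 10% Pd/C, EtOAc–MeOH, rt
Reagents that add atoms: none
Why: Catalytic hydrogenolysis of the two aryl benzyl ethers frees both phenols, and since C3 carries no benzylic C–heteroatom bond and the ring C–O bonds are not benzylic, the stereocentre and ring C should be unaffected.

**Compound list**
1 | 2-hydroxy-3,4-dimethoxybenzaldehyde | O=Cc1ccc(OC)c(OC)c1O | starting material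
2 | potassium 5-formyl-4-hydroxy-2,3-dimethoxyphenyl sulfate | O=Cc1cc(OS(=O)(=O)[O-])c(OC)c(OC)c1O.[K+] | intermediate
3 | 2,5-dihydroxy-3,4-dimethoxybenzaldehyde | O=Cc1cc(O)c(OC)c(OC)c1O | intermediate
4 | 5-(benzyloxy)-2-hydroxy-3,4-dimethoxybenzaldehyde | O=Cc1cc(OCc2ccccc2)c(OC)c(OC)c1O | intermediate
5 | tert-butyl [4-(benzyloxy)-6-formyl-2,3-dimethoxyphenyl] carbonate | O=Cc1cc(OCc2ccccc2)c(OC)c(OC)c1OC(=O)OC(C)(C)C | intermediate
6 | tert-butyl [4-(benzyloxy)-6-(hydroxymethyl)-2,3-dimethoxyphenyl] carbonate | COc1c(OC(=O)OC(C)(C)C)c(CO)cc(OCc2ccccc2)c1OC | intermediate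
7 | 2,3-dimethoxyphenol | COc1cccc(O)c1OC | starting material
8 | 6-bromo-2,3-dimethoxyphenol | COc1ccc(Br)c(O)c1OC | intermediate
9 | 2-(benzyloxy)-1-bromo-3,4-dimethoxybenzene | COc1ccc(Br)c(OCc2ccccc2)c1OC | intermediate
10 | (1R,2S)-trans-2-phenylcyclohexanol | O[C@@H]1CCCC[C@H]1c1ccccc1 | starting material
11 | trichloroethylene | ClC=C(Cl)Cl | starting material
12 | potassium (1R,2S)-2-phenylcyclohexanolate | [K+].[O-][C@@H]1CCCC[C@H]1c1ccccc1 | intermediate
13 | dichloroacetylene | ClC#CCl | intermediate
14 | (E)-1,2-dichlorovinyl (1R,2S)-2-phenylcyclohexyl ether | Cl/C=C(Cl)\O[C@@H]1CCCC[C@H]1c1ccccc1 | intermediate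
15 | chloroethynyl (1R,2S)-2-phenylcyclohexyl ether | ClC#CO[C@@H]1CCCC[C@H]1c1ccccc1 | intermediate
16 | lithium [(1R,2S)-2-phenylcyclohexyloxy]acetylide | [Li]C#CO[C@@H]1CCCC[C@H]1c1ccccc1 | intermediate
17 | chloro{[(1R,2S)-2-phenylcyclohexyloxy]ethynyl}zinc | Cl[Zn]C#CO[C@@H]1CCCC[C@H]1c1ccccc1 | intermediate
18 | [2-(benzyloxy)-3,4-dimethoxyphenyl]ethynyl (1R,2S)-2-phenylcyclohexyl ether | COc1ccc(C#CO[C@@H]2CCCC[C@H]2c3ccccc3)c(OCc4ccccc4)c1OC | intermediate
19 | (Z)-2-[2-(benzyloxy)-3,4-dimethoxyphenyl]vinyl (1R,2S)-2-phenylcyclohexyl ether | COc1ccc(/C=C\O[C@@H]2CCCC[C@H]2c3ccccc3)c(OCc4ccccc4)c1OC | intermediate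
20 | chloromagnesium alkoxide of 6 (benzylic O–MgCl, aryl O-Boc) | COc1c(OC(=O)OC(C)(C)C)c(CO[Mg]Cl)cc(OCc2ccccc2)c1OC | intermediate
21 | chloromagnesium 4-(benzyloxy)-6-{[(tert-butoxycarbonyl)oxy]methyl}-2,3-dimethoxyphenoxide | COc1c(O[Mg]Cl)c(COC(=O)OC(C)(C)C)cc(OCc2ccccc2)c1OC | intermediate
22 | 4-(benzyloxy)-2,3-dimethoxy-6-methylidenecyclohexa-2,4-dien-1-one (o-quinone methide) | C=C1C=C(OCc2ccccc2)C(OC)=C(OC)C1=O | intermediate
23 | (2S,3S)-6-(benzyloxy)-3-[2-(benzyloxy)-3,4-dimethoxyphenyl]-7,8-dimethoxy-2-{[(1R,2S)-2-phenylcyclohexyl]oxy}chroman (2,3-cis) | COc1ccc([C@H]2[C@@H](O[C@@H]5CCCC[C@H]5c6ccccc6)Oc3c(cc(OCc4ccccc4)c(OC)c3OC)C2)c(OCc7ccccc7)c1OC | intermediate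
24 | (3S)-6-(benzyloxy)-3-[2-(benzyloxy)-3,4-dimethoxyphenyl]-7,8-dimethoxy-3,4-dihydrochromenylium (C2 oxocarbenium ion) | COc1ccc([C@H]2C=[O+]c3c(cc(OCc4ccccc4)c(OC)c3OC)C2)c(OCc5ccccc5)c1OC | intermediate
25 | (3S)-6-(benzyloxy)-3-[2-(benzyloxy)-3,4-dimethoxyphenyl]-7,8-dimethoxychroman | COc1ccc([C@H]2COc3c(cc(OCc4ccccc4)c(OC)c3OC)C2)c(OCc5ccccc5)c1OC | intermediate
26 | (3S)-3-(2-hydroxy-3,4-dimethoxyphenyl)-7,8-dimethoxychroman-6-ol | COc1ccc([C@H]2COc3c(cc(O)c(OC)c3OC)C2)c(O)c1OC | target

**Step count**
Total: 12 steps. Longest linear sequence: 7 steps (1, 2, 3, 4, 10, 11, 12 from compound 1; equally 5, 6, 8, 9, 10, 11, 12 from compound 7).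

**Steps most likely to fail**

Step 10. The 2-phenylcyclohexyl group may discriminate poorly between the two faces of the β-aryl (Z)-enol ether, which would erode the configurational purity at C3. Capture of 22 by this hindered dienophile may also be slower than self-condensation of the quinone methide. The fallback keeps the cycloaddition only as the ring-forming event and sets C3 afterwards by catalyst control. It sets out from 23, as whatever diastereomer mixture is obtained. Camphorsulfonic acid in toluene at 80 °C should eliminate the auxiliary alcohol to give 6-(benzyloxy)-3-[2-(benzyloxy)-3,4-dimethoxyphenyl]-7,8-dimethoxy-4H-chromene F1. Asymmetric hydrogenation of this trisubstituted aryl enol ether (H2, CH2Cl2) with a cationic iridium complex [Ir(cod)(P,N)][B(C6H3(CF3)2)4] of a chiral phosphine–oxazoline ligand is the reaction type by which 4H- and 2H-chromenes are reduced to chromans. With the ligand enantiomer chosen for 3S it should give 25, where the route is rejoined.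

Step 11. The acetal may ionise at the ring oxygen (phenoxide as leaving group) and be reduced to an open-chain ether. Ion 24 may lose the C3 proton to a 4H-chromene that is re-reduced without selectivity. The neighbouring 2'-benzyloxy oxygen may also add to C2. The fallback reopens ring C and recloses it by O-alkylation. It sets out from 23. Dilute HCl in THF–water at 0 °C should hydrolyse the acetal, returning the auxiliary, to (3S)-6-(benzyloxy)-3-[2-(benzyloxy)-3,4-dimethoxyphenyl]-7,8-dimethoxychroman-2-ol F2. This is reduced at once with NaBH4 in EtOH at 0 °C, before the open hydroxy-aldehyde can enolise, to 4-(benzyloxy)-6-{(2S)-2-[2-(benzyloxy)-3,4-dimethoxyphenyl]-3-hydroxypropyl}-2,3-dimethoxyphenol F3. A Mitsunobu cyclisation (PPh3, DIAD, THF, 0 °C) then forms O1–C2 at the primary carbinol without touching C3 and comes back to the route at 25.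

Step 8. Oxidative addition to the hindered, electron-rich bromide 9 may be slow, so that alkynylzinc 17 or ynol ether 18 is lost through retro-ene fragmentation or hydration before coupling is complete. The fallback forms the enol-ether C–O bond instead of the aryl–alkyne bond. It sets out from 1 and 10. Benzylation of 1 (BnBr, K2CO3, DMF) should give 2-(benzyloxy)-3,4-dimethoxybenzaldehyde F4. Stork–Zhao olefination (Ph3PCH2I iodide, NaN(SiMe3)2, THF, −78 °C) should give 2-(benzyloxy)-1-[(Z)-2-iodoethenyl]-3,4-dimethoxybenzene F5. Copper-catalysed vinylation of alcohol 10 (copper iodide CuI, 3,4,7,8-tetramethyl-1,10-phenanthroline, Cs2CO3, toluene, 80 °C) proceeds with retention of alkene geometry and comes back to the route at 19, making steps 5 to 9 unnecessary.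

**Further compounds**
F1 | step 10 | 6-(benzyloxy)-3-[2-(benzyloxy)-3,4-dimethoxyphenyl]-7,8-dimethoxy-4H-chromene | COc1ccc(C2=COc3c(cc(OCc4ccccc4)c(OC)c3OC)C2)c(OCc5ccccc5)c1OC
F2 | step 11 | (3S)-6-(benzyloxy)-3-[2-(benzyloxy)-3,4-dimethoxyphenyl]-7,8-dimethoxychroman-2-ol | COc1ccc([C@H]2C(O)Oc3c(cc(OCc4ccccc4)c(OC)c3OC)C2)c(OCc5ccccc5)c1OC
F3 | step 11 | 4-(benzyloxy)-6-{(2S)-2-[2-(benzyloxy)-3,4-dimethoxyphenyl]-3-hydroxypropyl}-2,3-dimethoxyphenol | COc1ccc([C@@H](CO)Cc2cc(OCc3ccccc3)c(OC)c(OC)c2O)c(OCc4ccccc4)c1OC
F4 | step 8 | 2-(benzyloxy)-3,4-dimethoxybenzaldehyde | COc1ccc(C=O)c(OCc2ccccc2)c1OC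
F5 | step 8 | 2-(benzyloxy)-1-[(Z)-2-iodoethenyl]-3,4-dimethoxybenzene | COc1ccc(/C=C\I)c(OCc2ccccc2)c1OC
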